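## Structural features

Isolophirone C (20) is an achiral polyphenol (C30H22O8) built on a benzofuran. C2 carries a 4-hydroxyphenyl ring, C3 a 2,4-dihydroxybenzoyl group, and C5 a CH2CH2C(=O) chain ending in a second 2,4-dihydroxyphenyl ring; C4, C6 and C7 are unsubstituted. There is no stereocentre, so no neighbouring stereocentres have to be related. The only stereochemical element on the way is the E double bond of the chalcone intermediates, which the last step removes. The fragile parts are the five free phenols (two on oxidisable resorcinol rings), the two chelated ortho-hydroxyaryl ketones and the enolisable saturated ketone, so the phenols stay masked until one mild final unmasking. The real difficulty is the C3 diaryl ketone. Its carbonyl is wedged between the C2 aryl ring and the peri hydrogen at C4, and the resorcinol ring must be joined through the carbon ortho to one oxygen and para to the other. The same 2,4-dioxygenated aroyl unit also occurs a second time, attached differently (to the CH2CH2 chain), and the two must not be confused. The key step uses the C3 ketone carbon bonded to C1' of the resorcinol ring, whose neighbour C2' bears a hydroxyl. The bonds C(=O)–C1' and C2'–O are the pair formed when an aryne inserts into the acyl–oxygen bond of a benzofuran-3-carboxylic acid. Placing the second oxygen at C4' requires the aryne to be oriented; a chlorine at C6', later exchanged for hydrogen, does this.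

## Logic of the disconnections

20 ⇒ 19. No skeletal bond is cut. Going backwards, the four phenols that do not come from the insertion become benzyl ethers, C6' regains chlorine and the Cα–Cβ bond of the chain becomes an E double bond. One hydrogenation reverses all three changes, so the end game is a single step. The benzyl ethers keep earlier intermediates free of acidic O–H, the chlorine steers the aryne, and the enone removes acidic α-hydrogens from the key step. The demand on the forward step is that hydrogenation stops before the two aryl ketones or the furan double bond are touched.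

19 ⇒ 11 + 17 (through 18). The bonds C(=O)–C1' and C2'–O are cut. The ortho acyl/hydroxy pair is the retron of an aryne insertion into a carboxylic acid C–O bond. This splits the hindered ketone into a benzofuran acid and a six-carbon ring that arrives with its oxygen pattern already fixed. The forward step must add the carboxylate oxygen to the aryne carbon remote from chlorine, and must trap the resulting aryl anion on the ester carbonyl before it is protonated or loses chloride.

11 ⇒ 7 + 9 (through 10). The enone Cα=Cβ bond is cut as an aldol condensation, and the acid is traced back to its ethyl ester. Aldol condensation is the most reliable way to make a chalcone, and its basic medium also frees the acid in the same flask. The enone is thus proven stable to the ester cleavage, and no polymerisable aryl vinyl ketone is handled. The demand is an aldehyde at C5 and thermodynamic control for the E geometry.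

7 ⇒ 6 ⇒ 5. The C5–CHO bond is cut as a reductive carbonylation, then the O–S bond of the sulfonate. The annulation below delivers a phenol at C5, and the triflate turns it into a carbon electrophile. The demand is that CO insertion at palladium is faster than simple reduction of the aryl–palladium species.

5 ⇒ 2 + 3 (through 4). The bonds C3–C3a and O1–C2 are cut. The quinone supplies the benzo ring with O1 and the C5 oxygen; the β-ketoester supplies C2 and C3 with the aryl group and the ester in the right places. The whole core comes from two simple pieces in one step. The demand is Michael addition followed by cyclodehydration without redox side reactions of the quinone.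

2 ⇒ 1. The bond between the methyl carbon of the ketone and the ester carbonyl is cut (Claisen condensation with a carbonate ester). The forward step needs only irreversible enolate formation.

9 ⇒ 8. The two O–benzyl bonds are cut. The forward step must alkylate the chelated ortho hydroxyl as well as the para one.

17 ⇒ 14 (through 15 and 16) ⇒ 13 ⇒ 12. The C–Si and O–S bonds are cut first, tracing the silyl triflate to an ortho-bromophenol by silyl migration from oxygen to carbon. Then the C–Br and C–Cl bonds are cut as phenol-directed halogenations. The forward steps need halogenation ortho to the hydroxyl only, one halogen at a time, and metal–halogen exchange at bromine that leaves chlorine alone.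

## Other disconnections considered

Alternative 1: The furan ring is cut at C3–C3a and O1–C2. This divides the target into two C15 halves, the chalcone A1 and the dihydrochalcone A2. In the forward step Ag2O would oxidise both phenols. The phenoxyl radical of A1 carries spin on the carbon α to its carbonyl and would bond to the carbon ortho to oxygen in the radical of A2. After tautomerisation the phenol oxygen would add to the quinone methide and give the trans-dihydrobenzofuran A3. Dehydrogenation and cleavage of four methyl ethers would follow.
- In its favour: it is biomimetic and highly convergent. Both halves come in two or three steps from simple aromatic ketones and aldehydes, the C5 chain is in place from the start, and no transition-metal coupling is needed. On step economy it is clearly better than the chosen plan.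
- Against it: A1 is the more easily oxidised partner and its radical would pair with itself at least as readily as with the simple para-alkylphenol A2. Cross-coupling therefore competes with two homodimerisations and with C–O coupling. The two stereocentres of A3 are made only to be destroyed. The 3-acyl dihydrobenzofuran can open by retro-oxa-Michael reaction. Methyl ether cleavage with BBr3 is harsher than hydrogenolysis.
- Comparison: on structure, both plans form two bonds in the key step; this one builds the heterocycle, the chosen one builds the hindered ketone. On mechanism, the radical pairing has no built-in director, whereas the aryne addition is polar and steered by chlorine. The alternative wins on length, the chosen plan on control.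

Alternative 2: The benzo ring is cut at C3a–C4. The precursor is the dienylfuran A4, which already carries the C2 aryl and C3 aroyl groups. In the forward step light would turn the C6=C7 alkene from E to Z. The furan C3a=C7a bond and the methoxydiene would then close thermally in a disrotatory 6π process, and loss of methanol would aromatise the new ring to give A5.
- In its favour: the crowded C3 ketone is installed on a small furan before the ring system is congested. Its position needs no director and leaves no halogen to remove; on this point it equals or betters the chosen plan. The aromatisation is irreversible, and the key step needs no metal.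
- Against it: the triene includes an aromatic furan bond, so closure costs furan aromaticity and would need high temperature. The aroyl chromophore invites competing photochemistry. A4 is a sensitive enol ether–diene that needs a long linear preparation. After the key step the propanoate of A5 must still be made into the second aryl ketone by a Friedel–Crafts step onto a resorcinol diether, and five methyl ethers must be cleaved.
- Comparison: on structure, it builds the carbocycle, where the chosen plan buys it with the quinone. On mechanism, it is pericyclic and regiochemically unambiguous, but energetically demanding. On step economy it is clearly longer.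

Alternative 3: The furan C2=C3 bond is cut. The precursor is the phosphonium salt A6. On heating in toluene with Et3N, the ylide carbon would attack the neighbouring aryl ester carbonyl and expel Ph3PO to give the 5-bromobenzofuran ketone A7. The bromide would then be elaborated into the C5 chain much as the triflate is in the chosen plan, followed by hydrogenation and ether cleavage.
- In its favour: ring and C3 ketone arrive together without a metal. The resorcinol regiochemistry comes ready-made with an aroyl chloride, so there is no aryne orientation problem and no sacrificial chlorine; here it is better than the chosen plan. The bromide is a handle equal to the triflate. The route to the 3-aroylbenzofuran core should be shorter.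
- Against it: the ylide of A6 is stabilised by both the ketone and the aryl ring and is hindered, and an ester carbonyl is a poor Wittig acceptor. Preparing A6 needs two different acylations, one on carbon and one on oxygen, without acyl scrambling or O-acylation of the keto-ylide. The methyl ethers again need Lewis-acid cleavage, although benzyl ethers could be used to make the end game equal.
- Comparison: on structure, it forms the heterocycle and the ketone in one event. On mechanism, the doubt lies in the reactivity of a doubly stabilised ylide, against the doubt over anion capture in the chosen plan. On step economy it is equal or somewhat better. The chosen plan is kept because its key step settles the hindered ketone and the oxygen pattern in one operation under director control.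

Key step: step 10

Remarks on the chemistry:
- The regiochemistry of the insertion was rechecked atom by atom. Aryne 18 from 17 has chlorine next to the triple bond and the benzyloxy group meta to the carbon that receives oxygen. Compounds 11, 17 and 19 are mutually consistent and need no correction.
- The acid proton of 11 is taken up by fluoride and returned to the product phenoxide on work-up, so the net equation of step 10 consumes one CsF.
- Compounds 1, 3, 8 and 12 are assumed to be purchased.

## Route

Step 1
Reactants: 1 4'-(benzyloxy)acetophenone
Product: 2 ethyl 3-[4-(benzyloxy)phenyl]-3-oxopropanoate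
Conditions: NaH (2.5 equiv), (EtO)2CO, THF, reflux; then aq HCl
Reagents that add atoms: diethyl carbonate, CCOC(=O)OCC
Why: Crossed Claisen condensation; the sodium enolate of 1 is acylated by the non-enolisable carbonate and the product is drained as its stabilised β-ketoester enolate, which drives the equilibrium, while the benzyl ether is inert to NaH.

Step 2
Reactants: 2 ethyl 3-[4-(benzyloxy)phenyl]-3-oxopropanoate; 3 1,4-benzoquinone
Product: 5 ethyl 2-[4-(benzyloxy)phenyl]-5-hydroxy-1-benzofuran-3-carboxylate, via hydroquinone Michael adduct 4 (not isolated)
Conditions: ZnCl2 (1 equiv), EtOH, reflux, slow addition of 3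
Reagents that add atoms: none
Why: Michael addition–cyclodehydration, the oxygen counterpart of the Nenitzescu indole synthesis; ZnCl2 activates the quinone for attack by the β-ketoester carbon, adduct 4 aromatises to the hydroquinone, and its ortho hydroxyl condenses with the aryl ketone with loss of water, which fixes the ester at C3, the aryl at C2 and the hydroxyl at C5; slow addition of 3 limits oxidation of 4.

Step 3
Reactants: 5 ethyl 2-[4-(benzyloxy)phenyl]-5-hydroxy-1-benzofuran-3-carboxylate
Product: 6 ethyl 2-[4-(benzyloxy)phenyl]-5-{[(trifluoromethyl)sulfonyl]oxy}-1-benzofuran-3-carboxylate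
Conditions: Tf2O, pyridine, CH2Cl2, 0 °C
Reagents that add atoms: trifluoromethanesulfonic anhydride, O=S(=O)(OS(=O)(=O)C(F)(F)F)C(F)(F)F
Why: O-sulfonylation of the only free phenol; the ester and the benzyl ether do not react.

Step 4
Reactants: 6 ethyl 2-[4-(benzyloxy)phenyl]-5-{[(trifluoromethyl)sulfonyl]oxy}-1-benzofuran-3-carboxylate
Product: 7 ethyl 2-[4-(benzyloxy)phenyl]-5-formyl-1-benzofuran-3-carboxylate
Conditions: Pd(OAc)2 (5 mol %), dppp (5 mol %), CO (1 atm), Et3SiH (2 equiv), Et3N, DMF, 70 °C
Reagents that add atoms: carbon monoxide, [C-]#[O+]
Why: Palladium-catalysed reductive carbonylation of an aryl triflate; oxidative addition to zerovalent palladium, CO insertion to the acylpalladium species and hydride transfer from the silane release the aldehyde, and the chelating diphosphine suits triflates while ester and benzyl ether are spectators.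

Step 5
Reactants: 8 2',4'-dihydroxyacetophenone
Product: 9 2',4'-bis(benzyloxy)acetophenone
Conditions: BnBr (2.4 equiv), K2CO3, DMF, 70 °C
Reagents that add atoms: benzyl bromide, BrCc1ccccc1
Why: Williamson ether synthesis; DMF and warming overcome the hydrogen bond of the ortho hydroxyl so that both phenols are alkylated.

Step 6
Reactants: 7 ethyl 2-[4-(benzyloxy)phenyl]-5-formyl-1-benzofuran-3-carboxylate; 9 2',4'-bis(benzyloxy)acetophenone
Product: 11 2-[4-(benzyloxy)phenyl]-5-{(E)-3-[2,4-bis(benzyloxy)phenyl]-3-oxoprop-1-en-1-yl}-1-benzofuran-3-carboxylic acid, via chalcone ethyl ester 10 (not isolated)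
Conditions: 9 (1.1 equiv), aq KOH, EtOH/THF, rt; then H2O, 60 °C; then aq HCl
Reagents that add atoms: potassium hydroxide, [K+].[OH-]
Why: Claisen–Schmidt condensation; the enolate of 9 adds to the non-enolisable aldehyde 7 and E1cB dehydration gives the thermodynamically preferred E enone 10, after which the same hydroxide saponifies the ethyl ester on warming; the enone is formed under these conditions and is therefore stable to them.

Step 7
Reactants: 12 4-(benzyloxy)phenol
Product: 13 4-(benzyloxy)-2-chlorophenol
Conditions: SO2Cl2 (1.0 equiv), i-Bu2NH (cat.), toluene, 0 °C to rt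
Reagents that add atoms: sulfuryl chloride, O=S(=O)(Cl)Cl
Why: Electrophilic aromatic chlorination; the free hydroxyl is the strongest activator and its para position is blocked, so chlorine enters ortho to it, the amine catalyst reinforces ortho delivery and one equivalent limits dichlorination.

Step 8
Reactants: 13 4-(benzyloxy)-2-chlorophenol
Product: 14 4-(benzyloxy)-2-bromo-6-chlorophenol
Conditions: NBS (1.0 equiv), CH2Cl2, 0 °C
Reagents that add atoms: N-bromosuccinimide, O=C1CCC(=O)N1Br
Why: Electrophilic bromination at the one remaining position ortho to the hydroxyl; the positions ortho to the benzyloxy group are less activated and one of them is flanked by chlorine.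

Step 9
Reactants: 14 4-(benzyloxy)-2-bromo-6-chlorophenol
Product: 17 4-(benzyloxy)-2-chloro-6-(trimethylsilyl)phenyl trifluoromethanesulfonate, via aryl silyl ether 15 (not isolated), via lithium silylphenoxide 16 (not isolated)
Conditions: HMDS, THF, reflux, then evaporation; n-BuLi, THF, −78 °C; Tf2O, −78 °C to rt
Reagents that add atoms: 1,1,1,3,3,3-hexamethyldisilazane, C[Si](C)(C)N[Si](C)(C)C; trifluoromethanesulfonic anhydride, O=S(=O)(OS(=O)(=O)C(F)(F)F)C(F)(F)F
Why: O-silylation, then bromine–lithium exchange (faster at −78 °C than any reaction at the C–Cl bond or the benzylic CH2) gives an ortho-lithiated silyl ether that undergoes the retro-Brook 1,3-shift of silicon from oxygen to carbon, and phenoxide 16 is trapped by Tf2O; this is the standard entry to ortho-silylaryl triflates.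

Step 10
Reactants: 11 2-[4-(benzyloxy)phenyl]-5-{(E)-3-[2,4-bis(benzyloxy)phenyl]-3-oxoprop-1-en-1-yl}-1-benzofuran-3-carboxylic acid; 17 4-(benzyloxy)-2-chloro-6-(trimethylsilyl)phenyl trifluoromethanesulfonate
Product: 19 (E)-3-{3-[4-(benzyloxy)-2-chloro-6-hydroxybenzoyl]-2-[4-(benzyloxy)phenyl]-1-benzofuran-5-yl}-1-[2,4-bis(benzyloxy)phenyl]prop-2-en-1-one, via 5-(benzyloxy)-3-chlorobenzyne 18 (not isolated)
Conditions: 17 (1.5 equiv), CsF (4 equiv), THF, 125 °C (sealed vessel); then aq NH4Cl
Reagents that add atoms: none
Why: Fluoride attacks silicon in 17 and triflate leaves, releasing aryne 18, while fluoride also converts acid 11 into its cesium carboxylate. The chlorine beside the triple bond distorts 18 so that the aryne carbon remote from chlorine is the more electrophilic; the carboxylate oxygen adds there and the negative charge develops on the carbon next to chlorine, where it is stabilised inductively. That aryl anion lies ortho to the new aryl ester and attacks its carbonyl through a four-membered transition state, which opens by C–O cleavage to the ortho-acyl phenoxide, and work-up gives 19. The closest known reaction type is the formal insertion of arynes into the acyl–oxygen bond of aromatic and aliphatic carboxylic acids with CsF in hot THF, an aryne version of the anionic Fries acyl shift. No ring is closed and no stereocentre is formed; the E alkene is not involved. Two selectivities are needed: the orientation on the aryne, which chlorine secures against the weak opposing bias of the remote benzyloxy group so that this group ends para to the acyl carbon, and acyl capture ahead of protonation or chloride loss from the aryl anion, which is favoured by the aprotic medium, the high temperature, the intramolecular delivery and the absence of acidic C–H bonds in 11 (the enone has only vinylic hydrogens). The sparing solubility of CsF in THF meters the release of 18, so that the hindered, chelated product phenoxide is not arylated further.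

Step 11
Reactants: 19 (E)-3-{3-[4-(benzyloxy)-2-chloro-6-hydroxybenzoyl]-2-[4-(benzyloxy)phenyl]-1-benzofuran-5-yl}-1-[2,4-bis(benzyloxy)phenyl]prop-2-en-1-one
Product: 20 isolophirone C, 1-(2,4-dihydroxyphenyl)-3-[3-(2,4-dihydroxybenzoyl)-2-(4-hydroxyphenyl)-1-benzofuran-5-yl]propan-1-one
Conditions: H2 (1 atm), 10% Pd/C, Et3N (3 equiv), THF/MeOH, rt
Reagents that add atoms: none
Why: Heterogeneous hydrogenation combining alkene saturation, hydrogenolysis of four aryl benzyl ethers and hydrodechlorination of the aryl chloride; Et3N takes up HCl, speeds the C–Cl cleavage and disfavours over-reduction of the chelated aryl ketones, and no stereocentre is formed.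

## Compound list

1 | 4'-(benzyloxy)acetophenone | CC(=O)c1ccc(OCc2ccccc2)cc1 | starting material
2 | ethyl 3-[4-(benzyloxy)phenyl]-3-oxopropanoate | CCOC(=O)CC(=O)c1ccc(OCc2ccccc2)cc1 | intermediate
3 | 1,4-benzoquinone | O=C1C=CC(=O)C=C1 | starting material
4 | ethyl 3-[4-(benzyloxy)phenyl]-2-(2,5-dihydroxyphenyl)-3-oxopropanoate (racemic; not isolated) | CCOC(=O)C(C(=O)c1ccc(OCc2ccccc2)cc1)c1cc(O)ccc1O | intermediate
5 | ethyl 2-[4-(benzyloxy)phenyl]-5-hydroxy-1-benzofuran-3-carboxylate | CCOC(=O)c1c(-c2ccc(OCc3ccccc3)cc2)oc2ccc(O)cc12 | intermediate
6 | ethyl 2-[4-(benzyloxy)phenyl]-5-{[(trifluoromethyl)sulfonyl]oxy}-1-benzofuran-3-carboxylate | CCOC(=O)c1c(-c2ccc(OCc3ccccc3)cc2)oc2ccc(OS(=O)(=O)C(F)(F)F)cc12 | intermediate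
7 | ethyl 2-[4-(benzyloxy)phenyl]-5-formyl-1-benzofuran-3-carboxylate | CCOC(=O)c1c(-c2ccc(OCc3ccccc3)cc2)oc2ccc(C=O)cc12 | intermediate
8 | 2',4'-dihydroxyacetophenone | CC(=O)c1ccc(O)cc1O | starting material
9 | 2',4'-bis(benzyloxy)acetophenone | CC(=O)c1ccc(OCc2ccccc2)cc1OCc1ccccc1 | intermediate
10 | ethyl 2-[4-(benzyloxy)phenyl]-5-{(E)-3-[2,4-bis(benzyloxy)phenyl]-3-oxoprop-1-en-1-yl}-1-benzofuran-3-carboxylate (not isolated) | CCOC(=O)c1c(-c2ccc(OCc3ccccc3)cc2)oc2ccc(/C=C/C(=O)c3ccc(OCc4ccccc4)cc3OCc3ccccc3)cc12 | intermediate
11 | 2-[4-(benzyloxy)phenyl]-5-{(E)-3-[2,4-bis(benzyloxy)phenyl]-3-oxoprop-1-en-1-yl}-1-benzofuran-3-carboxylic acid | OC(=O)c1c(-c2ccc(OCc3ccccc3)cc2)oc2ccc(/C=C/C(=O)c3ccc(OCc4ccccc4)cc3OCc3ccccc3)cc12 | intermediate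
12 | 4-(benzyloxy)phenol | Oc1ccc(OCc2ccccc2)cc1 | starting material
13 | 4-(benzyloxy)-2-chlorophenol | Oc1ccc(OCc2ccccc2)cc1Cl | intermediate
14 | 4-(benzyloxy)-2-bromo-6-chlorophenol | Oc1c(Cl)cc(OCc2ccccc2)cc1Br | intermediate
15 | [4-(benzyloxy)-2-bromo-6-chlorophenoxy]trimethylsilane (not isolated) | C[Si](C)(C)Oc1c(Cl)cc(OCc2ccccc2)cc1Br | intermediate
16 | lithium 4-(benzyloxy)-2-chloro-6-(trimethylsilyl)phenoxide (not isolated) | [Li+].[O-]c1c(Cl)cc(OCc2ccccc2)cc1[Si](C)(C)C | intermediate
17 | 4-(benzyloxy)-2-chloro-6-(trimethylsilyl)phenyl trifluoromethanesulfonate | C[Si](C)(C)c1cc(OCc2ccccc2)cc(Cl)c1OS(=O)(=O)C(F)(F)F | intermediate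
18 | 5-(benzyloxy)-3-chlorobenzyne (5-(benzyloxy)-3-chloro-1,2-didehydrobenzene; not isolated) | ClC1=CC(OCc2ccccc2)=CC#C1 | intermediate
19 | (E)-3-{3-[4-(benzyloxy)-2-chloro-6-hydroxybenzoyl]-2-[4-(benzyloxy)phenyl]-1-benzofuran-5-yl}-1-[2,4-bis(benzyloxy)phenyl]prop-2-en-1-one | O=C(c1c(Cl)cc(OCc2ccccc2)cc1O)c1c(-c2ccc(OCc3ccccc3)cc2)oc2ccc(/C=C/C(=O)c3ccc(OCc4ccccc4)cc3OCc3ccccc3)cc12 | intermediate
20 | isolophirone C, 1-(2,4-dihydroxyphenyl)-3-[3-(2,4-dihydroxybenzoyl)-2-(4-hydroxyphenyl)-1-benzofuran-5-yl]propan-1-one | O=C(CCc1ccc2oc(-c3ccc(O)cc3)c(C(=O)c3ccc(O)cc3O)c2c1)c1ccc(O)cc1O | target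

## Step count and risks

Total: 11 steps. Longest linear sequence: 7 steps (steps 1, 2, 3, 4, 6, 10, 11). The aryne branch (steps 7–9) and the ketone branch (step 5) join at steps 10 and 6.

Least certain steps:

Step 10 (key step). Four processes could divert it:
- protonation of the aryl anion before it reaches the ester carbonyl, which would stop at simple O-arylation;
- loss of chloride from the ortho-chloroaryl anion, which would start a second aryne;
- slow acyl capture, because the carbonyl is screened by the C2 aryl ring and the C4 hydrogen;
- further arylation of the product phenoxide by excess aryne.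

Fallback, from 11 back to the route at 20: 11 would be converted with oxalyl chloride and catalytic DMF in CH2Cl2 into 2-[4-(benzyloxy)phenyl]-5-{(E)-3-[2,4-bis(benzyloxy)phenyl]-3-oxoprop-1-en-1-yl}-1-benzofuran-3-carbonyl chloride F1. Friedel–Crafts acylation of commercial 1,3-bis(benzyloxy)benzene with F1 (SnCl4, CH2Cl2, −20 °C) should occur at the position ortho to one ether and para to the other. It would give (E)-3-{3-[2,4-bis(benzyloxy)benzoyl]-2-[4-(benzyloxy)phenyl]-1-benzofuran-5-yl}-1-[2,4-bis(benzyloxy)phenyl]prop-2-en-1-one F2. Any benzyl group lost to the Lewis acid would not matter, since H2 over Pd/C in EtOAc/MeOH would then saturate the alkene and cleave all benzyl ethers to give 20.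

Step 4. Reduction of the arylpalladium intermediate by the silane before CO insertion, or sluggish oxidative addition into the electron-rich triflate, would erode the formylation.

Fallback, from 6 back to the route at 10: 9 would be α-methylenated (paraformaldehyde, diisopropylammonium trifluoroacetate, THF, reflux) to 1-[2,4-bis(benzyloxy)phenyl]prop-2-en-1-one F3. A Mizoroki–Heck reaction of 6 with F3 (Pd(OAc)2, PPh3, Et3N, DMF, 90 °C) would give 10 directly. Compound 10 would then be saponified as in the second half of step 6 to reach 11.

Step 9. The silyl shift may be incomplete, butyllithium may be consumed unproductively if O-silylation of the doubly ortho-substituted phenol is incomplete, and the hindered phenoxide may be triflated slowly while Tf2O is consumed by THF.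

Fallback, from 14 back to the route at 17: 14 would be treated with n-BuLi (2.2 equiv, THF, −78 °C) to form the O,C-dilithio species, which would be silylated with Me3SiCl to [4-(benzyloxy)-2-chloro-6-(trimethylsilyl)phenoxy]trimethylsilane F4. Mild aqueous acid would cleave the O–Si bond to give isolable 4-(benzyloxy)-2-chloro-6-(trimethylsilyl)phenol F5. F5 would be triflated separately (Tf2O, pyridine, CH2Cl2, 0 °C) to 17.

Step 11. Hydrogenolysis of the benzyl ethers may stall in the presence of the amine, or prolonged exposure may begin to reduce an aryl ketone.

Fallback, from 19 back to the route at 20: the benzyl ethers would first be removed without hydrogen (BCl3, pentamethylbenzene, CH2Cl2, −78 °C) to give (E)-3-[3-(2-chloro-4,6-dihydroxybenzoyl)-2-(4-hydroxyphenyl)-1-benzofuran-5-yl]-1-(2,4-dihydroxyphenyl)prop-2-en-1-one F6. A short hydrogenation of F6 (H2, Pd/C, Et3N, MeOH, rt) would then only saturate the alkene and replace chlorine by hydrogen, giving 20.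

## Further compounds

F1 | step 10 | 2-[4-(benzyloxy)phenyl]-5-{(E)-3-[2,4-bis(benzyloxy)phenyl]-3-oxoprop-1-en-1-yl}-1-benzofuran-3-carbonyl chloride | ClC(=O)c1c(-c2ccc(OCc3ccccc3)cc2)oc2ccc(/C=C/C(=O)c3ccc(OCc4ccccc4)cc3OCc3ccccc3)cc12
F2 | step 10 | (E)-3-{3-[2,4-bis(benzyloxy)benzoyl]-2-[4-(benzyloxy)phenyl]-1-benzofuran-5-yl}-1-[2,4-bis(benzyloxy)phenyl]prop-2-en-1-one | O=C(c1ccc(OCc2ccccc2)cc1OCc1ccccc1)c1c(-c2ccc(OCc3ccccc3)cc2)oc2ccc(/C=C/C(=O)c3ccc(OCc4ccccc4)cc3OCc3ccccc3)cc12
F3 | step 4 | 1-[2,4-bis(benzyloxy)phenyl]prop-2-en-1-one | C=CC(=O)c1ccc(OCc2ccccc2)cc1OCc1ccccc1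
F4 | step 9 | [4-(benzyloxy)-2-chloro-6-(trimethylsilyl)phenoxy]trimethylsilane | C[Si](C)(C)Oc1c(Cl)cc(OCc2ccccc2)cc1[Si](C)(C)C
F5 | step 9 | 4-(benzyloxy)-2-chloro-6-(trimethylsilyl)phenol | Oc1c(Cl)cc(OCc2ccccc2)cc1[Si](C)(C)C
F6 | step 11 | (E)-3-[3-(2-chloro-4,6-dihydroxybenzoyl)-2-(4-hydroxyphenyl)-1-benzofuran-5-yl]-1-(2,4-dihydroxyphenyl)prop-2-en-1-one | O=C(c1c(Cl)cc(O)cc1O)c1c(-c2ccc(O)cc2)oc2ccc(/C=C/C(=O)c3ccc(O)cc3O)cc12
A1 | alternative 1 | (E)-1-(2,4-dimethoxyphenyl)-3-(4-hydroxyphenyl)prop-2-en-1-one | COc1ccc(C(=O)/C=C/c2ccc(O)cc2)c(OC)c1
A2 | alternative 1 | 1-(2,4-dimethoxyphenyl)-3-(4-hydroxyphenyl)propan-1-one | COc1ccc(C(=O)CCc2ccc(O)cc2)c(OC)c1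
A3 | alternative 1 | trans-3-(2,4-dimethoxybenzoyl)-5-[3-(2,4-dimethoxyphenyl)-3-oxopropyl]-2-(4-hydroxyphenyl)-2,3-dihydro-1-benzofuran (racemic; the 2R,3R enantiomer drawn) | COc1ccc(C(=O)CCc2ccc3O[C@@H](c4ccc(O)cc4)[C@H](C(=O)c4ccc(OC)cc4OC)c3c2)c(OC)c1
A4 | alternative 2 | methyl (5E)-6-[4-(2,4-dimethoxybenzoyl)-5-(4-methoxyphenyl)furan-2-yl]-4-(methoxymethylidene)hex-5-enoate (enol ether geometry not specified) | COC=C(CCC(=O)OC)/C=C/c1cc(C(=O)c2ccc(OC)cc2OC)c(-c2ccc(OC)cc2)o1
A5 | alternative 2 | methyl 3-[3-(2,4-dimethoxybenzoyl)-2-(4-methoxyphenyl)-1-benzofuran-5-yl]propanoate | COC(=O)CCc1ccc2oc(-c3ccc(OC)cc3)c(C(=O)c3ccc(OC)cc3OC)c2c1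
A6 | alternative 3 | {1-[5-bromo-2-(4-methoxybenzoyloxy)phenyl]-2-(2,4-dimethoxyphenyl)-2-oxoethyl}triphenylphosphonium bromide (racemic) | COc1ccc(cc1)C(=O)Oc1ccc(Br)cc1C(C(=O)c1ccc(OC)cc1OC)[P+](c1ccccc1)(c1ccccc1)c1ccccc1.[Br-]
A7 | alternative 3 | [5-bromo-2-(4-methoxyphenyl)-1-benzofuran-3-yl](2,4-dimethoxyphenyl)methanone | COc1ccc(cc1)-c1oc2ccc(Br)cc2c1C(=O)c1ccc(OC)cc1OC
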